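**Retrosynthetic overview**
- The target is the penta-MOM ether after one final acetal cleavage.
- Both 2,4-dioxygenated aryl ketones come from one double addition of 2,4-bis(methoxymethoxy)phenyllithium to a bis-Weinreb amide; the C5 acrylamide arm comes from a Heck reaction on a 5-chloro-2,3-dihydrobenzofuran.
- Key disconnection: the central benzene ring and the dihydrofuran ring are opened together to a 3-chloro-6-(homopropargyloxy)pyridazine (intramolecular inverse-electron-demand Diels–Alder reaction, then loss of N2).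
- The pyridazinyl ether comes from SNAr of 3,6-dichloropyridazine with an Evans syn-aldol adduct of a but-3-ynoyl imide and 4-(methoxymethoxy)benzaldehyde; this aldol sets C2 and C3 (syn in the chain becomes trans in the ring).
- Ring order: the three outer benzene rings are bought; the dihydrofuran ring and the central benzene ring form in the same operation (step 5); no ring is formed afterwards.

Assumption: but-3-ynoic acid, 4-(methoxymethoxy)benzaldehyde, N-methoxy-N-methylprop-2-enamide and 4-bromobenzene-1,3-diol are taken as catalogue compounds; the target SMILES is read as (2S,3S), trans, E-alkene.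

**Route**

Step 1
Reactants: 1 but-3-ynoic acid; 2 (S)-4-benzyl-1,3-oxazolidin-2-one
Product: 5 (4S)-4-benzyl-3-(but-3-ynoyl)-1,3-oxazolidin-2-one, via but-3-ynoyl chloride 3 (not isolated), via lithium oxazolidinide 4 (not isolated)
Conditions: 1, (COCl)2, DMF (cat.), CH2Cl2, 0 °C, volatiles stripped cold; 2, n-BuLi, THF, −78 °C; then 3 into 4, −78 °C, 30 min
Reagents that add atoms: none
Why: N-acylation of the lithiated Evans auxiliary by the acid chloride (nucleophilic acyl substitution) is fast at −78 °C and uses no amine base, which keeps the propargyl unit from isomerising to the allene; no stereocenter is formed.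

Step 2
Reactants: 5 (4S)-4-benzyl-3-(but-3-ynoyl)-1,3-oxazolidin-2-one; 6 4-(methoxymethoxy)benzaldehyde
Product: 9 (4S)-4-benzyl-3-{(2S,3S)-2-ethynyl-3-hydroxy-3-[4-(methoxymethoxy)phenyl]propanoyl}-1,3-oxazolidin-2-one, via boron enolate 7 (not isolated), via boron aldolate 8 (not isolated)
Conditions: Bu2BOTf, i-Pr2NEt, CH2Cl2, −78 → 0 °C; 6, −78 → 0 °C; then pH 7 buffer, MeOH, 30% H2O2, 0 °C
Reagents that add atoms: none
Why: Evans syn-aldol reaction, in which the (Z)-boron enolate reacts at its α-carbon through a closed Zimmerman–Traxler chair on the face away from the benzyl group, so the (S)-auxiliary gives the (2S,3S) syn adduct and thereby sets both stereocenters of the target.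

Step 3
Reactants: 9 (4S)-4-benzyl-3-{(2S,3S)-2-ethynyl-3-hydroxy-3-[4-(methoxymethoxy)phenyl]propanoyl}-1,3-oxazolidin-2-one
Product: 10 (2S,3S)-2-ethynyl-3-hydroxy-N-methoxy-3-[4-(methoxymethoxy)phenyl]-N-methylpropanamide
Conditions: MeNHOMe, AlMe3, CH2Cl2, −20 → 0 °C; aq. KNaC4H4O6 work-up
Reagents that add atoms: N,O-dimethylhydroxylamine, CNOC
Why: Weinreb transamidation with the aluminium amide, directed to the exocyclic carbonyl by the aluminium alkoxide of the free β-hydroxyl, releases the auxiliary without touching either stereocenter.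

Step 4
Reactants: 10 (2S,3S)-2-ethynyl-3-hydroxy-N-methoxy-3-[4-(methoxymethoxy)phenyl]-N-methylpropanamide; 11 3,6-dichloropyridazine
Product: 13 (2S,3S)-3-[(6-chloropyridazin-3-yl)oxy]-2-ethynyl-N-methoxy-3-[4-(methoxymethoxy)phenyl]-N-methylpropanamide, via sodium alkoxide 12 (not isolated)
Conditions: NaN(SiMe3)2 (1.0 equiv), THF, −78 °C; then 11, −78 → 0 °C
Reagents that add atoms: none
Why: SNAr (addition–elimination) of the alkoxide on the doubly activated dichloropyridazine stops after one substitution because the new alkoxy group deactivates the ring, and since the carbinol C–O bond is not broken the configuration is retained (one equivalent of base and low temperature hold back retro-aldol and E1cB loss).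

Step 5 (key step)
Reactants: 13 (2S,3S)-3-[(6-chloropyridazin-3-yl)oxy]-2-ethynyl-N-methoxy-3-[4-(methoxymethoxy)phenyl]-N-methylpropanamide
Product: 15 (2S,3S)-5-chloro-N-methoxy-2-[4-(methoxymethoxy)phenyl]-N-methyl-2,3-dihydro-1-benzofuran-3-carboxamide, via bridged cycloadduct 14 (not isolated)
Conditions: 1,2-dichlorobenzene (0.02 M), 180 °C, sealed tube, 16 h
Reagents that add atoms: none
Why: Intramolecular inverse-electron-demand Diels–Alder reaction of the chloropyridazine (C3 and C6 as diene termini) with the tethered terminal alkyne, followed by retro-Diels–Alder loss of N2, is an established reaction type for alkynyl-tethered pyridazines and closes the dihydrofuran ring and the benzene ring in one operation, while the two tether stereocenters are spectators so the syn-aldol pattern appears as the trans-(2S,3S) ring.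

Step 6
Reactants: 15 (2S,3S)-5-chloro-N-methoxy-2-[4-(methoxymethoxy)phenyl]-N-methyl-2,3-dihydro-1-benzofuran-3-carboxamide; 16 N-methoxy-N-methylprop-2-enamide
Product: 17 (2S,3S)-N-methoxy-5-{(E)-3-[methoxy(methyl)amino]-3-oxoprop-1-enyl}-2-[4-(methoxymethoxy)phenyl]-N-methyl-2,3-dihydro-1-benzofuran-3-carboxamide
Conditions: Pd2(dba)3 (2 mol%), [HP(t-Bu)3]BF4 (8 mol%), Cy2NMe, 1,4-dioxane, 110 °C
Reagents that add atoms: none
Why: Mizoroki–Heck reaction, where the bulky electron-rich phosphine lets zerovalent palladium insert into the electron-rich aryl chloride, syn-insertion and syn-β-hydride elimination give the E-alkene, and the amine base can only hold C3 in the thermodynamically preferred trans arrangement it already has.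

Step 7
Reactants: 18 4-bromobenzene-1,3-diol
Product: 19 1-bromo-2,4-bis(methoxymethoxy)benzene
Conditions: MOMCl, i-Pr2NEt, CH2Cl2, 0 °C → rt
Reagents that add atoms: chloromethyl methyl ether (MOMCl), COCCl
Why: O-alkylation of both phenols (Williamson-type acetal protection) gives ethers that survive the aryllithium and whose ortho oxygen stabilises it.

Step 8
Reactants: 17 (2S,3S)-N-methoxy-5-{(E)-3-[methoxy(methyl)amino]-3-oxoprop-1-enyl}-2-[4-(methoxymethoxy)phenyl]-N-methyl-2,3-dihydro-1-benzofuran-3-carboxamide; 19 1-bromo-2,4-bis(methoxymethoxy)benzene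
Product: 22 (E)-1-[2,4-bis(methoxymethoxy)phenyl]-3-{(2S,3S)-3-[2,4-bis(methoxymethoxy)benzoyl]-2-[4-(methoxymethoxy)phenyl]-2,3-dihydro-1-benzofuran-5-yl}prop-2-en-1-one, via aryllithium 20 (not isolated), via dilithium bis-adduct 21 (not isolated)
Conditions: 19 (3.2 equiv), n-BuLi (3.0 equiv), THF, −78 °C; then 17, −78 → −20 °C; sat. aq. NH4Cl
Reagents that add atoms: none
Why: Bromine–lithium exchange followed by Weinreb ketone synthesis at both amides at once, in which each chelated tetrahedral adduct blocks over-addition and conjugate addition until the quench, and C3 stays trans because that is its thermodynamic configuration.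

Step 9
Reactants: 22 (E)-1-[2,4-bis(methoxymethoxy)phenyl]-3-{(2S,3S)-3-[2,4-bis(methoxymethoxy)benzoyl]-2-[4-(methoxymethoxy)phenyl]-2,3-dihydro-1-benzofuran-5-yl}prop-2-en-1-one
Product: 23 (E)-1-(2,4-dihydroxyphenyl)-3-[(2S,3S)-3-(2,4-dihydroxybenzoyl)-2-(4-hydroxyphenyl)-2,3-dihydro-1-benzofuran-5-yl]prop-2-en-1-one
Conditions: 3 M HCl, MeOH–THF, 40 °C
Reagents that add atoms: none
Why: Acid-catalysed acetal cleavage (transacetalisation to methanol) removes all five MOM groups, and the mild temperature avoids flavanone closure of the 2'-hydroxychalcone and ionisation of the benzylic C2–O bond.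

**Compound list**

1 | but-3-ynoic acid | C#CCC(=O)O | starting material
2 | (S)-4-benzyl-1,3-oxazolidin-2-one | O=C1N[C@@H](Cc2ccccc2)CO1 | starting material
3 | but-3-ynoyl chloride | C#CCC(=O)Cl | intermediate (not isolated)
4 | lithium (S)-4-benzyl-2-oxo-1,3-oxazolidin-3-ide | [Li+].O=C1[N-][C@@H](Cc2ccccc2)CO1 | intermediate (not isolated)
5 | (4S)-4-benzyl-3-(but-3-ynoyl)-1,3-oxazolidin-2-one | C#CCC(=O)N1[C@@H](Cc2ccccc2)COC1=O | intermediate
6 | 4-(methoxymethoxy)benzaldehyde | COCOc1ccc(C=O)cc1 | starting material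
7 | (4S)-4-benzyl-3-[(1Z)-1-(dibutylboranyloxy)but-1-en-3-yn-1-yl]-1,3-oxazolidin-2-one (boron enolate of 5) | C#C/C=C(\OB(CCCC)CCCC)N1[C@@H](Cc2ccccc2)COC1=O | intermediate (not isolated)
8 | (4S)-4-benzyl-3-{(2S,3S)-3-(dibutylboranyloxy)-2-ethynyl-3-[4-(methoxymethoxy)phenyl]propanoyl}-1,3-oxazolidin-2-one (boron aldolate) | C#C[C@H](C(=O)N1[C@@H](Cc2ccccc2)COC1=O)[C@@H](c1ccc(OCOC)cc1)OB(CCCC)CCCC | intermediate (not isolated)
9 | (4S)-4-benzyl-3-{(2S,3S)-2-ethynyl-3-hydroxy-3-[4-(methoxymethoxy)phenyl]propanoyl}-1,3-oxazolidin-2-one | C#C[C@H](C(=O)N1[C@@H](Cc2ccccc2)COC1=O)[C@@H](c1ccc(OCOC)cc1)O | intermediate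
10 | (2S,3S)-2-ethynyl-3-hydroxy-N-methoxy-3-[4-(methoxymethoxy)phenyl]-N-methylpropanamide | C#C[C@H](C(=O)N(C)OC)[C@@H](c1ccc(OCOC)cc1)O | intermediate
11 | 3,6-dichloropyridazine | Clc1ccc(Cl)nn1 | starting material
12 | sodium alkoxide of 10 | C#C[C@H](C(=O)N(C)OC)[C@@H](c1ccc(OCOC)cc1)[O-].[Na+] | intermediate (not isolated)
13 | (2S,3S)-3-[(6-chloropyridazin-3-yl)oxy]-2-ethynyl-N-methoxy-3-[4-(methoxymethoxy)phenyl]-N-methylpropanamide | C#C[C@H](C(=O)N(C)OC)[C@@H](c1ccc(OCOC)cc1)Oc1ccc(Cl)nn1 | intermediate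
14 | dihydrofuran-fused 2,3-diazabicyclo[2.2.2]octa-2,5,7-triene cycloadduct of 13 (bridgehead configuration not defined) | C1=C2[C@H](C(=O)N(C)OC)[C@@H](c3ccc(OCOC)cc3)OC24N=NC1(Cl)C=C4 | intermediate (not isolated)
15 | (2S,3S)-5-chloro-N-methoxy-2-[4-(methoxymethoxy)phenyl]-N-methyl-2,3-dihydro-1-benzofuran-3-carboxamide | Clc1ccc2c(c1)[C@H](C(=O)N(C)OC)[C@@H](c1ccc(OCOC)cc1)O2 | intermediate
16 | N-methoxy-N-methylprop-2-enamide | C=CC(=O)N(C)OC | starting material
17 | (2S,3S)-N-methoxy-5-{(E)-3-[methoxy(methyl)amino]-3-oxoprop-1-enyl}-2-[4-(methoxymethoxy)phenyl]-N-methyl-2,3-dihydro-1-benzofuran-3-carboxamide | CON(C)C(=O)/C=C/c1ccc2c(c1)[C@H](C(=O)N(C)OC)[C@@H](c1ccc(OCOC)cc1)O2 | intermediate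
18 | 4-bromobenzene-1,3-diol | Oc1ccc(Br)c(O)c1 | starting material
19 | 1-bromo-2,4-bis(methoxymethoxy)benzene | COCOc1ccc(Br)c(OCOC)c1 | intermediate
20 | [2,4-bis(methoxymethoxy)phenyl]lithium | [Li]c1ccc(OCOC)cc1OCOC | intermediate (not isolated)
21 | dilithium bis(hemiaminal alkoxide) formed from 17 and two molecules of 20 (new carbinol centers not defined) | CON(C)C([O-])(/C=C/c1ccc2c(c1)[C@H](C([O-])(N(C)OC)c1ccc(OCOC)cc1OCOC)[C@@H](c1ccc(OCOC)cc1)O2)c1ccc(OCOC)cc1OCOC.[Li+].[Li+] | intermediate (not isolated)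
22 | (E)-1-[2,4-bis(methoxymethoxy)phenyl]-3-{(2S,3S)-3-[2,4-bis(methoxymethoxy)benzoyl]-2-[4-(methoxymethoxy)phenyl]-2,3-dihydro-1-benzofuran-5-yl}prop-2-en-1-one | COCOc1ccc(C(=O)/C=C/c2ccc3c(c2)[C@H](C(=O)c2ccc(OCOC)cc2OCOC)[C@@H](c2ccc(OCOC)cc2)O3)c(OCOC)c1 | intermediate
23 | (E)-1-(2,4-dihydroxyphenyl)-3-[(2S,3S)-3-(2,4-dihydroxybenzoyl)-2-(4-hydroxyphenyl)-2,3-dihydro-1-benzofuran-5-yl]prop-2-en-1-one | O=C(/C=C/c1ccc2c(c1)[C@H](C(=O)c1ccc(O)cc1O)[C@@H](c1ccc(O)cc1)O2)c1ccc(O)cc1O | target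

**Step count**
Total: 9 steps. Longest linear sequence: 8 steps (steps 1–6, 8, 9, from but-3-ynoic acid); step 7 is a one-step side branch.

**Three steps most likely to fail**

Step 5 (cycloaddition). At 180 °C the pyridazinyloxy group of 13 can be lost by thermal syn-elimination, helped by the acidic hydrogen between the amide and the alkyne, before the cycloaddition takes place. The fallback carries the future C3 carbonyl through the cycloaddition at the alcohol oxidation level, so that no acidic hydrogen flanks the leaving group. It sets out from 9. LiBH4 (THF–MeOH, 0 °C) removes the auxiliary reductively and gives the diol (1S,2R)-2-ethynyl-1-[4-(methoxymethoxy)phenyl]propane-1,3-diol F1. t-BuPh2SiCl and imidazole silylate only the primary hydroxyl and give (1S,2R)-2-{[tert-butyl(diphenyl)silyl]oxymethyl}-1-[4-(methoxymethoxy)phenyl]but-3-yn-1-ol F2. NaN(SiMe3)2 and then 11 give the pyridazinyl ether 3-chloro-6-{(1S,2R)-2-{[tert-butyl(diphenyl)silyl]oxymethyl}-1-[4-(methoxymethoxy)phenyl]but-3-ynoxy}pyridazine F3. Heating in 1,2-dichlorobenzene at 200 °C brings about the same cycloaddition and N2 loss and gives tert-butyl{[(2S,3R)-5-chloro-2-[4-(methoxymethoxy)phenyl]-2,3-dihydro-1-benzofuran-3-yl]methoxy}diphenylsilane F4. Bu4NF in THF gives the alcohol [(2S,3R)-5-chloro-2-[4-(methoxymethoxy)phenyl]-2,3-dihydro-1-benzofuran-3-yl]methanol F5. TEMPO (cat.) and PhI(OAc)2 in MeCN–H2O give the acid (2S,3S)-5-chloro-2-[4-(methoxymethoxy)phenyl]-2,3-dihydro-1-benzofuran-3-carboxylic acid F6. Coupling of the acid with MeNHOMe·HCl (carbodiimide, HOBt, i-Pr2NEt) comes back to the route at 15.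

Step 2 (aldol). Imide 5 and its enolate can isomerise to the allenoyl imide, and the conjugated enolate may react at its remote carbon. The fallback replaces the alkyne by a 2-bromoalkene, which cannot form an allene and which gives the same arene carbons once HBr is lost after the cycloaddition. It sets out from 2. Acylation with 3-bromobut-3-enoic acid by the protocol of step 1 gives (4S)-4-benzyl-3-(3-bromobut-3-enoyl)-1,3-oxazolidin-2-one F7. The same boron aldol with 6 gives the syn adduct (4S)-4-benzyl-3-{(2S,3S)-2-(1-bromoethenyl)-3-hydroxy-3-[4-(methoxymethoxy)phenyl]propanoyl}-1,3-oxazolidin-2-one F8. AlMe3 and MeNHOMe give the Weinreb amide (2S,3S)-2-(1-bromoethenyl)-3-hydroxy-N-methoxy-3-[4-(methoxymethoxy)phenyl]-N-methylpropanamide F9. NaN(SiMe3)2 and 11 give the pyridazinyl ether (2S,3S)-2-(1-bromoethenyl)-3-[(6-chloropyridazin-3-yl)oxy]-N-methoxy-3-[4-(methoxymethoxy)phenyl]-N-methylpropanamide F10. Heating as in step 5 (cycloaddition of the bromoalkene, loss of N2, then loss of HBr) comes back to the route at 15.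

Step 8 (double aryl addition). Aryllithium 20 is hindered and basic, and the C3 hydrogen of 17 is benzylic and α to an amide, so enolisation may outrun addition at the C3 amide. The fallback goes through the far more electrophilic aldehydes. It sets out from 17. i-Bu2AlH (THF, −78 °C) reduces both Weinreb amides and gives the dialdehyde (2S,3S)-2-[4-(methoxymethoxy)phenyl]-5-[(E)-3-oxoprop-1-enyl]-2,3-dihydro-1-benzofuran-3-carbaldehyde F11. Aryllithium 20 (2.5 equiv, −78 °C) adds to both formyl groups and gives the bis-carbinol (E)-1-[2,4-bis(methoxymethoxy)phenyl]-3-{(2S,3R)-3-{[2,4-bis(methoxymethoxy)phenyl](hydroxy)methyl}-2-[4-(methoxymethoxy)phenyl]-2,3-dihydro-1-benzofuran-5-yl}prop-2-en-1-ol F12 as a mixture of carbinol epimers. Dess–Martin periodinane (CH2Cl2, NaHCO3) oxidises both carbinols and comes back to the route at 22.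

**Further compounds**

F1 | step 5 | (1S,2R)-2-ethynyl-1-[4-(methoxymethoxy)phenyl]propane-1,3-diol | C#C[C@H](CO)[C@@H](c1ccc(OCOC)cc1)O
F2 | step 5 | (1S,2R)-2-{[tert-butyl(diphenyl)silyl]oxymethyl}-1-[4-(methoxymethoxy)phenyl]but-3-yn-1-ol | C#C[C@H](CO[Si](c1ccccc1)(c1ccccc1)C(C)(C)C)[C@@H](c1ccc(OCOC)cc1)O
F3 | step 5 | 3-chloro-6-{(1S,2R)-2-{[tert-butyl(diphenyl)silyl]oxymethyl}-1-[4-(methoxymethoxy)phenyl]but-3-ynoxy}pyridazine | C#C[C@H](CO[Si](c1ccccc1)(c1ccccc1)C(C)(C)C)[C@@H](c1ccc(OCOC)cc1)Oc1ccc(Cl)nn1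
F4 | step 5 | tert-butyl{[(2S,3R)-5-chloro-2-[4-(methoxymethoxy)phenyl]-2,3-dihydro-1-benzofuran-3-yl]methoxy}diphenylsilane | Clc1ccc2c(c1)[C@H](CO[Si](c1ccccc1)(c1ccccc1)C(C)(C)C)[C@@H](c1ccc(OCOC)cc1)O2
F5 | step 5 | [(2S,3R)-5-chloro-2-[4-(methoxymethoxy)phenyl]-2,3-dihydro-1-benzofuran-3-yl]methanol | Clc1ccc2c(c1)[C@H](CO)[C@@H](c1ccc(OCOC)cc1)O2
F6 | step 5 | (2S,3S)-5-chloro-2-[4-(methoxymethoxy)phenyl]-2,3-dihydro-1-benzofuran-3-carboxylic acid | Clc1ccc2c(c1)[C@H](C(=O)O)[C@@H](c1ccc(OCOC)cc1)O2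
F7 | step 2 | (4S)-4-benzyl-3-(3-bromobut-3-enoyl)-1,3-oxazolidin-2-one | C=C(Br)CC(=O)N1[C@@H](Cc2ccccc2)COC1=O
F8 | step 2 | (4S)-4-benzyl-3-{(2S,3S)-2-(1-bromoethenyl)-3-hydroxy-3-[4-(methoxymethoxy)phenyl]propanoyl}-1,3-oxazolidin-2-one | C=C(Br)[C@H](C(=O)N1[C@@H](Cc2ccccc2)COC1=O)[C@@H](c1ccc(OCOC)cc1)O
F9 | step 2 | (2S,3S)-2-(1-bromoethenyl)-3-hydroxy-N-methoxy-3-[4-(methoxymethoxy)phenyl]-N-methylpropanamide | C=C(Br)[C@H](C(=O)N(C)OC)[C@@H](c1ccc(OCOC)cc1)O
F10 | step 2 | (2S,3S)-2-(1-bromoethenyl)-3-[(6-chloropyridazin-3-yl)oxy]-N-methoxy-3-[4-(methoxymethoxy)phenyl]-N-methylpropanamide | C=C(Br)[C@H](C(=O)N(C)OC)[C@@H](c1ccc(OCOC)cc1)Oc1ccc(Cl)nn1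
F11 | step 8 | (2S,3S)-2-[4-(methoxymethoxy)phenyl]-5-[(E)-3-oxoprop-1-enyl]-2,3-dihydro-1-benzofuran-3-carbaldehyde | O=C/C=C/c1ccc2c(c1)[C@H](C=O)[C@@H](c1ccc(OCOC)cc1)O2
F12 | step 8 | (E)-1-[2,4-bis(methoxymethoxy)phenyl]-3-{(2S,3R)-3-{[2,4-bis(methoxymethoxy)phenyl](hydroxy)methyl}-2-[4-(methoxymethoxy)phenyl]-2,3-dihydro-1-benzofuran-5-yl}prop-2-en-1-ol (carbinol centers not defined) | COCOc1ccc(C(O)/C=C/c2ccc3c(c2)[C@H](C(O)c2ccc(OCOC)cc2OCOC)[C@@H](c2ccc(OCOC)cc2)O3)c(OCOC)c1
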